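## Analysis of the target

Target 9 is a 3,4-dihydro-2H-chromen-2-one (numbering O1, C2, C3, C4, C4a, C5–C8, C8a; the aryl group on C4 is C1′–C6′). The lactone ring O1–C2–C3–C4–C4a–C8a is fused to a phloroglucinol ring with free hydroxyls on C5 and C7, hydrogen on C6 and a 3-phenylpropanoyl group on C8. The carbocycle is therefore the A ring of a dihydrochalcone.

The only stereocentre is C4, a doubly benzylic methine bearing the 4-hydroxyphenyl group, C4a and the C3 methylene. With the priorities C4a > C1′ > C3 > H the SMILES descriptor reads 4S. Nothing else in the molecule can relay it, so it must come from a catalyst.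

The constitution hides a second problem. O1 sits on C8a, the carbon between the acyl-bearing C8 and C4a. Closure of the same hydroxy acid on the C5 oxygen would give the 6-acyl isomer. The two lactones can interconvert only through the ring-opened acid or ester, so the choice must be made once and then kept away from nucleophiles.

Sensitive sites are the aryl-ester lactone (alcoholysis, hydrolysis, attack by the enolate of the neighbouring ketone), the three phenols on electron-rich rings, and the C4–C4a bond. That bond joins a para-hydroxybenzylic carbon to a phloroglucinol ring and can ionise in strong acid, which would racemise C4.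

The synthesis is hard in two places only: facial control at a diarylmethine whose two aryl groups are sterically alike, and the O1-versus-O5 decision.

## Retrosynthetic reasoning

Ring positions of the precursors are named by their future chromanone numbers.

**9 ⇒ 8 (O–benzyl bonds).** The last step should be a non-nucleophilic unmasking, because only nucleophiles can move the lactone from O1 to O5. Both phenols that need masking, O5 on the phloroglucinol ring and O4′ on the aryl group, are therefore carried as benzyl ethers and released together by hydrogenolysis.

**8 ⇒ 6 + 7 (C2–C3 and C2–O1).** C2 is the only carbon at the carboxyl oxidation level. It lies between a phenolic oxygen and a methylene whose neighbour is the stereocentre. Cutting both of its ring bonds removes it as carbon monoxide 7 and reduces the chiral lactone to the achiral 1,1-diarylethene 6. In the forward direction a chiral palladium hydride must add hydride to one face of the diaryl carbon (making C4–H), insert 7 at the CH2 terminus (C3–C2) and let the ortho phenol close the ring (C2–O1). This cut was chosen because the prochiral carbon of 6 carries two aryl groups that differ as much as possible for a metal: one has an ortho hydroxyl that binds palladium and later becomes O1. It also means the lactone is formed in a non-nucleophilic medium with only one hydroxyl within reach.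

**6 ⇒ 4 + 5 (C4–C4a).** The 1,1-diarylethene is the Markovnikov hydroarylation product of the terminal alkyne 5 with the electron-rich ring of 4. Ketone 4 has a mirror plane, so its two ring CH positions are equivalent and so are its two free hydroxyls. No regiochemical question arises, and the carbon that is attacked automatically lies between the free hydroxyl (future O1) and the benzylated oxygen (future O5).

**4 ⇒ 3 (O5–benzyl).** The benzyl group on the oxygen para to the ketone is the regiochemical lock of the route. It is placed by substrate control, since that hydroxyl is the most acidic and the only one not hydrogen-bonded to the ketone.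

**3 ⇒ 1 + 2 (C8–acyl).** Friedel–Crafts acylation of the threefold symmetric triol 1 with acid chloride 2 sets the dihydrochalcone ketone first, while all ring positions are still equivalent.

## Alternatives that were turned down

**Alternative 1:** the textbook disconnection, C4–C4a together with O1–C2.
- Forward key step: acid-promoted hydroarylation of 4-hydroxycinnamic acid A1 by ketone 3, followed by lactonisation.
- Why turned down:
  - The electrophile is a planar benzylic cation (a protonated quinone methide), so the product is the racemate A2 of 9 and a resolution is needed.
  - The intermediate hydroxy acid has two free ortho hydroxyls, so the 6-acyl lactone A3 forms beside A2.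
  - The acid that makes the C4–C4a bond can also break it, so stereocontrol cannot be added afterwards.
  - Enantioselective versions of the same bond construction on 4 exist as a reaction type (a chiral carbene turns an ynal into an unsaturated acyl azolium, which the phenol captures and which rearranges). They ask a ketone-chelated, conjugation-deactivated phenol to act first as O-nucleophile and then as the π-component of a [3,3] shift into a position flanked by two ortho substituents. This is the first-drawn strategy with a catalyst added, and it is kept only as the fallback for the key step.

**Alternative 2:** disconnection of the C4–C1′ bond.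
- Forward key step: rhodium-catalysed asymmetric conjugate addition (Hayashi–Miyaura type) of [4-(benzyloxy)phenyl]boronic acid A5 to the coumarin A4 (5-benzyloxy-7-hydroxy-8-(3-phenylpropanoyl)-2H-chromen-2-one), itself made from 4 and a propiolate ester.
- Why turned down:
  - The C3=C4 bond of a coumarin is a vinylogous aryl ester with residual aromatic stabilisation and is a poor acceptor.
  - In A4 the acceptor carbon is peri to the benzyloxy group on C5, so aryl transfer must go to the most hindered position of the ring system.
  - The aqueous basic medium needed for transmetalation also opens aryl lactones, and protodeboronation of the electron-rich A5 competes.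
  - A4 costs as many steps as 6, so nothing is gained.

**Alternative 3:** biomimetic construction of the phloroglucinol ring (bonds C5–C6 of the arene, after C4–C4a and O1–C2).
- Forward sequence: 6-phenylhexane-2,4-dione A6 is condensed with a malonyl bis-electrophile to the acylpyranone A7 (4-hydroxy-6-methyl-5-(3-phenylpropanoyl)-2H-pyran-2-one), a masked tetraketide. Asymmetric Michael addition–lactonisation with an unsaturated acyl azolium gives the bicyclic lactone A8. In A8 the lactone oxygen already sits on the future C8a, next to the acyl-bearing carbon. Opening the pyranone and Claisen condensation of its C-methyl group onto the pyranone carbonyl (future C5) would fold the chain into the arene, as chalcone synthase does.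
- Why turned down:
  - The enol-ester lactone O1–C2 of A8 has a vinylogous carboxylate as leaving group. It is more electrophilic than the pyranone carbonyl, so any base or nucleophile able to open the pyranone opens the lactone first.
  - After aromatisation both ortho hydroxyls are free, and the O1/O5 decision that A8 had encoded is lost.
  - The methylene of the 3-phenylpropanoyl group competes with the methyl group as Claisen nucleophile.
  - Three to four steps would be spent building a benzene ring that can be bought.

Key step: step 4

Assumption: the SMILES descriptor is read as 4S (C4a > C1′ > C3 > H), and compounds 1, 2, 5 and 7 are taken as purchased.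

## Route

Step 1
Reactants: 1 benzene-1,3,5-triol (phloroglucinol); 2 3-phenylpropanoyl chloride
Product: 3 3-phenyl-1-(2,4,6-trihydroxyphenyl)propan-1-one
Conditions: AlCl3 (3.5 equiv), PhNO2–CH2Cl2, 0 °C → 50 °C; then ice/aq. HCl
Reagents that add atoms: none
Why: Friedel–Crafts C-acylation of a ring whose three CH positions are equivalent; the first acyl group deactivates the ring and holds the Lewis acid as a chelate, so the reaction should stop at the monoketone.

Step 2
Reactants: 3 3-phenyl-1-(2,4,6-trihydroxyphenyl)propan-1-one
Product: 4 1-[4-(benzyloxy)-2,6-dihydroxyphenyl]-3-phenylpropan-1-one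
Conditions: BnBr (1.0 equiv), K2CO3 (1.1 equiv), acetone, 0 °C → rt
Reagents that add atoms: benzyl bromide, BrCc1ccccc1
Why: Williamson ether synthesis under substrate control: the hydroxyl para to the ketone (future O5) is the most acidic and the only one not hydrogen-bonded to the carbonyl group, so one equivalent of base and halide should alkylate it alone; the product keeps a mirror plane, which makes the two free hydroxyls and the two ring CH positions equivalent.

Step 3
Reactants: 4 1-[4-(benzyloxy)-2,6-dihydroxyphenyl]-3-phenylpropan-1-one; 5 1-(benzyloxy)-4-ethynylbenzene
Product: 6 1-[4-(benzyloxy)-3-{1-[4-(benzyloxy)phenyl]ethenyl}-2,6-dihydroxyphenyl]-3-phenylpropan-1-one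
Conditions: Ph3PAuNTf2 (3 mol %), 4 (1.3 equiv), 5 added slowly, 1,2-dichloroethane, 50 °C
Reagents that add atoms: none
Why: Intermolecular Markovnikov hydroarylation (Friedel–Crafts alkenylation) of a gold-activated terminal arylalkyne by an electron-rich arene; either of the two equivalent ring CH positions of 4 attacks the internal alkyne carbon, whose cationic character is stabilised by the 4-benzyloxyphenyl group, and protodeauration should give the 1,1-diarylethene with the new substituent between the free hydroxyl and the benzyl ether.

Step 4
Reactants: 6 1-[4-(benzyloxy)-3-{1-[4-(benzyloxy)phenyl]ethenyl}-2,6-dihydroxyphenyl]-3-phenylpropan-1-one; 7 carbon monoxide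
Product: 8 (4S)-5-(benzyloxy)-4-[4-(benzyloxy)phenyl]-7-hydroxy-8-(3-phenylpropanoyl)-3,4-dihydro-2H-chromen-2-one
Conditions: Pd2(dba)3 (2.5 mol %), WingPhos (6 mol %, the antipode that delivers hydride to the Re face of C4), MsOH (10 mol %), CO (5 bar), toluene, 60 °C
Reagents that add atoms: none
Why: A palladium hydride, formed from zerovalent palladium and the sulfonic acid, adds across the 1,1-diarylethene with hydride going to the diaryl carbon (C4) and palladium to the CH2 terminus (C3); 7 inserts into the primary alkyl–palladium bond, and the neighbouring phenol attacks the acylpalladium to release the lactone and regenerate the hydride. The closest known reaction type is the palladium-catalysed asymmetric hydroesterification (cyclocarbonylation) of 2-(1-arylvinyl)phenols, formed in situ from diarylmethyl carbinols, to 4-aryl-3,4-dihydrocoumarins with P-stereogenic bisphosphines. The lactone ring closes in the 6-exo-trig mode by acyl substitution at C2 by the future O1, the only hydroxyl ortho to the side chain because the other ortho oxygen (O5) is benzylated; the hydroxyl on future C7 is remote and hydrogen-bonded to the ketone. The C4 stereocentre is created in the hydropalladation and is controlled by the ligand: the phenol binds palladium and fixes the trioxygenated ring, and the chiral pocket of the bisphosphine then decides which alkene face receives hydride; delivery to the Re face (trioxygenated aryl > benzyloxyphenyl > CH2) gives 4S. The step needs anti-Markovnikov insertion, which the substrate secures because the other regiochemistry would put palladium on a tertiary, doubly benzylic carbon that inserts CO poorly and reverts. It also needs CO capture to be faster than β-hydride elimination, which the CO pressure secures, so that the face selection is not eroded. The aryl ketone and the benzyl ethers are inert to palladium hydride and CO under these conditions.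

Step 5
Reactants: 8 (4S)-5-(benzyloxy)-4-[4-(benzyloxy)phenyl]-7-hydroxy-8-(3-phenylpropanoyl)-3,4-dihydro-2H-chromen-2-one
Product: 9 (4S)-5,7-dihydroxy-4-(4-hydroxyphenyl)-8-(3-phenylpropanoyl)-3,4-dihydro-2H-chromen-2-one
Conditions: H2 (1 atm), 10% Pd/C, EtOAc, rt
Reagents that add atoms: none
Why: Hydrogenolysis of both benzyl aryl ethers in one operation; the non-nucleophilic solvent keeps the aryl lactone closed so that O1 stays on C8a, the chelated aryl ketone should be reduced far more slowly than the ethers are cleaved, and C4 carries no heteroatom and is not touched, so the 4S configuration is carried through.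

## Compound list

1 | benzene-1,3,5-triol (phloroglucinol) | Oc1cc(O)cc(O)c1 | starting material
2 | 3-phenylpropanoyl chloride | O=C(Cl)CCc1ccccc1 | starting material
3 | 3-phenyl-1-(2,4,6-trihydroxyphenyl)propan-1-one | O=C(CCc1ccccc1)c1c(O)cc(O)cc1O | intermediate
4 | 1-[4-(benzyloxy)-2,6-dihydroxyphenyl]-3-phenylpropan-1-one | O=C(CCc1ccccc1)c1c(O)cc(OCc2ccccc2)cc1O | intermediate
5 | 1-(benzyloxy)-4-ethynylbenzene | C#Cc1ccc(OCc2ccccc2)cc1 | starting material
6 | 1-[4-(benzyloxy)-3-{1-[4-(benzyloxy)phenyl]ethenyl}-2,6-dihydroxyphenyl]-3-phenylpropan-1-one | O=C(CCc1ccccc1)c1c(O)cc(OCc2ccccc2)c(C(=C)c2ccc(OCc3ccccc3)cc2)c1O | intermediate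
7 | carbon monoxide | [C-]#[O+] | starting material
8 | (4S)-5-(benzyloxy)-4-[4-(benzyloxy)phenyl]-7-hydroxy-8-(3-phenylpropanoyl)-3,4-dihydro-2H-chromen-2-one | O=C1C[C@@H](c2ccc(OCc3ccccc3)cc2)c2c(OCc3ccccc3)cc(O)c(C(=O)CCc3ccccc3)c2O1 | intermediate
9 | (4S)-5,7-dihydroxy-4-(4-hydroxyphenyl)-8-(3-phenylpropanoyl)-3,4-dihydro-2H-chromen-2-one | O=C1C[C@@H](c2ccc(O)cc2)c2c(O)cc(O)c(C(=O)CCc3ccccc3)c2O1 | target

## Step count and risk

Total step count: 5. Longest linear sequence: 5 steps (1 → 3 → 4 → 6 → 8 → 9).

**Step 4 (key step).**
- What may go wrong: loss of facial selectivity if hydropalladation becomes reversible (β-hydride elimination outrunning CO insertion). The alkene is hindered, because the trioxygenated ring is twisted out of the alkene plane by two ortho substituents, so insertion may be slow. The electron-rich alkene may also oligomerise under acid before it is carbonylated.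
- Fallback (another bond set, known reaction types), setting out from 4 and 5 and returning at 8: alkyne 5 is deprotonated with n-BuLi in THF at −78 °C and formylated with DMF to give 3-[4-(benzyloxy)phenyl]prop-2-ynal F1. Ketone 4 and F1 are combined with a chiral aminoindanol-derived N-mesityl triazolium carbene precatalyst in toluene at 40 °C. The carbene converts the ynal by internal redox into an α,β-unsaturated acyl azolium, one of the two equivalent free hydroxyls of 4 adds to it, a [3,3] sigmatropic shift of the Coates–Claisen type forms C4–C4a under catalyst control, and the same oxygen closes the lactone. This should give 8 directly, with the catalyst antipode chosen for 4S. The benzyl ether on O5 fixes the regiochemistry here as well.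

**Step 3.**
- What may go wrong: over-reaction. This could be a second alkenylation at the remaining ring CH, addition of a second arene to the product alkene, or O–H addition across the alkyne instead of C–H addition.
- Fallback (cross-coupling in place of Friedel–Crafts chemistry), setting out from 4 and 5 and returning at 6: ketone 4 is iodinated at one of its two equivalent ring CH positions with N-iodosuccinimide in MeCN at 0 °C to give 1-[4-(benzyloxy)-2,6-dihydroxy-3-iodophenyl]-3-phenylpropan-1-one F2. Alkyne 5 is converted by copper-catalysed α-selective protoboration (CuCl, an N-heterocyclic carbene ligand, NaOtBu, B2pin2, MeOH, THF) into 2-{1-[4-(benzyloxy)phenyl]ethenyl}-4,4,5,5-tetramethyl-1,3,2-dioxaborolane F3. Suzuki–Miyaura coupling of F2 with F3 (Pd(dppf)Cl2, K3PO4, dioxane–water, 80 °C) should give 6.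

**Step 2.**
- What may go wrong: over-alkylation (a second benzylation on a chelated hydroxyl) and C-benzylation of the ambident phloroglucinol anion.
- Fallback (protect all, then remove selectively), setting out from 3 and returning at 4: exhaustive benzylation (excess BnBr, K2CO3, DMF, 80 °C) gives 3-phenyl-1-[2,4,6-tris(benzyloxy)phenyl]propan-1-one F4. BCl3 (2.2 equiv, CH2Cl2, −78 °C) then cleaves only the two benzyl ethers ortho to the ketone, because boron is delivered by chelation to the carbonyl oxygen, and should leave 4.

**Step 5.**
- What may go wrong: over-reduction (hydrogenolysis of the aryl ketone towards the methylene compound), or solvolytic opening of the aryl lactone if a nucleophilic solvent or wet catalyst is used.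
- Fallback (Lewis-acid cleavage in place of hydrogenation), setting out from 8 and returning at 9 with no new compound (F0): BCl3 with pentamethylbenzene as benzyl-cation scavenger in CH2Cl2 at −78 °C removes both benzyl groups under anhydrous, non-nucleophilic and non-reducing conditions.

## Further compounds

F1 | step 4 | 3-[4-(benzyloxy)phenyl]prop-2-ynal | O=CC#Cc1ccc(OCc2ccccc2)cc1
F2 | step 3 | 1-[4-(benzyloxy)-2,6-dihydroxy-3-iodophenyl]-3-phenylpropan-1-one | O=C(CCc1ccccc1)c1c(O)cc(OCc2ccccc2)c(I)c1O
F3 | step 3 | 2-{1-[4-(benzyloxy)phenyl]ethenyl}-4,4,5,5-tetramethyl-1,3,2-dioxaborolane | C=C(B1OC(C)(C)C(C)(C)O1)c1ccc(OCc2ccccc2)cc1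
F4 | step 2 | 3-phenyl-1-[2,4,6-tris(benzyloxy)phenyl]propan-1-one | O=C(CCc1ccccc1)c1c(OCc2ccccc2)cc(OCc2ccccc2)cc1OCc1ccccc1
F0 | step 5 | none | none
A1 | alternative 1 | (E)-4-hydroxycinnamic acid | OC(=O)/C=C/c1ccc(O)cc1
A2 | alternative 1 | racemic 5,7-dihydroxy-4-(4-hydroxyphenyl)-8-(3-phenylpropanoyl)-3,4-dihydro-2H-chromen-2-one | O=C1CC(c2ccc(O)cc2)c2c(O)cc(O)c(C(=O)CCc3ccccc3)c2O1
A3 | alternative 1 | racemic 5,7-dihydroxy-4-(4-hydroxyphenyl)-6-(3-phenylpropanoyl)-3,4-dihydro-2H-chromen-2-one | O=C1CC(c2ccc(O)cc2)c2c(O)c(C(=O)CCc3ccccc3)c(O)cc2O1
A4 | alternative 2 | 5-(benzyloxy)-7-hydroxy-8-(3-phenylpropanoyl)-2H-chromen-2-one | O=c1ccc2c(OCc3ccccc3)cc(O)c(C(=O)CCc3ccccc3)c2o1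
A5 | alternative 2 | [4-(benzyloxy)phenyl]boronic acid | OB(O)c1ccc(OCc2ccccc2)cc1
A6 | alternative 3 | 6-phenylhexane-2,4-dione | CC(=O)CC(=O)CCc1ccccc1
A7 | alternative 3 | 4-hydroxy-6-methyl-5-(3-phenylpropanoyl)-2H-pyran-2-one | Cc1oc(=O)cc(O)c1C(=O)CCc1ccccc1
A8 | alternative 3 | (4S)-4-[4-(benzyloxy)phenyl]-7-methyl-8-(3-phenylpropanoyl)-3,4-dihydro-2H,5H-pyrano[4,3-b]pyran-2,5-dione | O=C1C[C@@H](c3ccc(OCc4ccccc4)cc3)C2=C(O1)C(C(=O)CCc3ccccc3)=C(C)OC2=O
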